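The route rests on cutting the C1–C7a bond of the indane. C7a of resorcinol ring A lies meta to O-4 and O-6, so no Friedel–Crafts-type closure can form this bond. A bromine carried in from 5-bromoresorcinol marks the carbon instead. One intramolecular 5-exo-trig Mizoroki–Heck reaction closes the five-membered ring. By syn insertion and syn loss of H-1 it converts an E-styrene into the E-benzylidene and leaves C2 and C3 untouched. The precursor is an acyclic aryl bromide, hepta-O-isopropyl protected, with both stereocentres and the E-alkene in place. The dyad comes from a phosphoric-acid-catalysed o-quinone methide/enol union. The alkene comes from a Julia–Kocienski olefination with the sulfone on C1.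

Key step: step 14

Remarks (indane numbering C1, C2, C3, C3a, C7a is used for these atoms in all intermediates)
- Stereochemical bookkeeping: the target is (1E,2S,3S), with the aryl groups at C2 and C3 trans. In the chroman intermediate the 2,4-dioxygenated ring is the fused ring and ring A is the substituent. The same dyad therefore appears there as the 3,4-cis isomer.
- Assumption: (R)-TRIP is written for the (3S,4S)-chromanol. The sense of induction is to be confirmed on that compound, and the antipodal acid is taken if it proves opposite.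

Step 1
Reactants: 1 5-bromoresorcinol
Product: 2 1-bromo-3,5-diisopropoxybenzene
Conditions: 2-bromopropane, K2CO3, DMF, 60 °C
Reagents that add atoms: 2-bromopropane, CC(C)Br
Why: Williamson ether synthesis on both phenols, in which the aryl bromide is inert to carbonate.

Step 2
Reactants: 2 1-bromo-3,5-diisopropoxybenzene
Product: 3 1-bromo-2-iodo-3,5-diisopropoxybenzene
Conditions: NIS, MeCN, 0 °C to rt, dark
Reagents that add atoms: N-iodosuccinimide, O=C1CCC(=O)N1I
Why: Electrophilic aromatic iodination should go para to one isopropoxy group and ortho to the other, next to bromine, because the site between the two isopropoxy groups is the more crowded one.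

Step 3
Reactants: 4 2,4-dihydroxybenzaldehyde
Product: 5 2-hydroxy-4-isopropoxybenzaldehyde
Conditions: 2-bromopropane (1.1 equiv), K2CO3 (1.1 equiv), DMF, 40 °C
Reagents that add atoms: 2-bromopropane, CC(C)Br
Why: Regioselective Williamson etherification, since the 2-OH is hydrogen-bonded to the formyl group and is the poorer nucleophile, so that O-4 is alkylated.

Step 4
Reactants: 3 1-bromo-2-iodo-3,5-diisopropoxybenzene; 5 2-hydroxy-4-isopropoxybenzaldehyde
Product: 8 (±)-2-[(2-bromo-4,6-diisopropoxyphenyl)(hydroxy)methyl]-5-isopropoxyphenol, via aryl Grignard reagent 6 (not isolated), via magnesium phenoxide 7 (not isolated)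
Conditions: 3, i-PrMgCl·LiCl, THF, −25 °C; 5, i-PrMgCl (1 equiv), THF, −25 °C; combine, −25 to 0 °C; aq NH4Cl
Reagents that add atoms: none
Why: Iodine–magnesium exchange is far faster at C–I than at C–Br and the ortho-bromoaryl Grignard reagent should not collapse to an aryne below 0 °C, so Grignard 1,2-addition to the pre-formed phenoxide gives the benzhydrol, whose carbinol centre is erased in step 7 and may be racemic.

Step 5
Reactants: 9 3,5-dihydroxyphenylacetic acid
Product: 10 isopropyl (3,5-diisopropoxyphenyl)acetate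
Conditions: 2-bromopropane (excess), K2CO3, DMF, 60 °C
Reagents that add atoms: 2-bromopropane, CC(C)Br
Why: Williamson etherification of both phenols with concurrent O-alkylation of the carboxylate gives the fully protected ester in one operation.

Step 6
Reactants: 10 isopropyl (3,5-diisopropoxyphenyl)acetate
Product: 11 (3,5-diisopropoxyphenyl)acetaldehyde
Conditions: DIBAL-H (1.1 equiv), toluene, −78 °C; Rochelle salt
Reagents that add atoms: none
Why: Partial DIBAL-H reduction of an ester, in which the aluminium hemiacetal of the bulky isopropyl ester should survive at −78 °C and release the aldehyde only on work-up.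

Step 7
Reactants: 8 (±)-2-[(2-bromo-4,6-diisopropoxyphenyl)(hydroxy)methyl]-5-isopropoxyphenol; 11 (3,5-diisopropoxyphenyl)acetaldehyde
Product: 13 (3S,4S)-4-(2-bromo-4,6-diisopropoxyphenyl)-3-(3,5-diisopropoxyphenyl)-7-isopropoxychroman-2-ol (3,4-cis; anomer mixture), via o-quinone methide 12 (not isolated)
Conditions: (R)-TRIP (10 mol %), 11 (2 equiv), 3 Å MS, CHCl3, 0 °C to rt
Reagents that add atoms: none
Why: Known Brønsted-acid-catalysed addition of arylacetaldehyde enols to o-quinone methides made in situ from o-hydroxybenzhydrols (formal [4+2] with hemiacetalisation): the chiral phosphate dehydrates 8 to 12 and holds its oxygen and the enol O–H of 11 in one hydrogen-bonded array, so one face of the methide carbon is attacked (sets C3), the compact arrangement places both aryl groups cis on the new chroman (sets C2 relative to C3), and closure to the lactol keeps the α-aryl aldehyde from enolising.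

Step 8
Reactants: 13 (3S,4S)-4-(2-bromo-4,6-diisopropoxyphenyl)-3-(3,5-diisopropoxyphenyl)-7-isopropoxychroman-2-ol
Product: 14 (2S,3S)-3-(2-bromo-4,6-diisopropoxyphenyl)-2-(3,5-diisopropoxyphenyl)-3-(2-hydroxy-4-isopropoxyphenyl)propan-1-ol
Conditions: NaBH4, THF–EtOH, −10 °C; aq NH4Cl
Reagents that add atoms: none
Why: Borohydride reduction of a lactol through its open hydroxy-aldehyde form should be faster at low temperature than enolisation, so C2 keeps its configuration and is no longer epimerisable afterwards.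

Step 9
Reactants: 14 (2S,3S)-3-(2-bromo-4,6-diisopropoxyphenyl)-2-(3,5-diisopropoxyphenyl)-3-(2-hydroxy-4-isopropoxyphenyl)propan-1-ol
Product: 15 (2S,3S)-3-(2-bromo-4,6-diisopropoxyphenyl)-3-(2,4-diisopropoxyphenyl)-2-(3,5-diisopropoxyphenyl)propan-1-ol
Conditions: 2-bromopropane, K2CO3, DMF, 55 °C
Reagents that add atoms: 2-bromopropane, CC(C)Br
Why: Chemoselective Williamson etherification, because carbonate deprotonates only the phenol, and capping it prevents chroman formation in the following Mitsunobu step.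

Step 10
Reactants: 15 (2S,3S)-3-(2-bromo-4,6-diisopropoxyphenyl)-3-(2,4-diisopropoxyphenyl)-2-(3,5-diisopropoxyphenyl)propan-1-ol
Product: 16 5-{[(2S,3S)-3-(2-bromo-4,6-diisopropoxyphenyl)-3-(2,4-diisopropoxyphenyl)-2-(3,5-diisopropoxyphenyl)propyl]sulfanyl}-1-phenyl-1H-tetrazole
Conditions: 1-phenyl-1H-tetrazole-5-thiol, PPh3, DIAD, THF, 0 °C to rt
Reagents that add atoms: 1-phenyl-1H-tetrazole-5-thiol, Sc1nnnn1-c1ccccc1
Why: Mitsunobu thioetherification of a primary alcohol with an acidic heteroaryl thiol proceeds by SN2 at C1 and does not involve the stereocentres.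

Step 11
Reactants: 16 5-{[(2S,3S)-3-(2-bromo-4,6-diisopropoxyphenyl)-3-(2,4-diisopropoxyphenyl)-2-(3,5-diisopropoxyphenyl)propyl]sulfanyl}-1-phenyl-1H-tetrazole
Product: 17 5-{[(2S,3S)-3-(2-bromo-4,6-diisopropoxyphenyl)-3-(2,4-diisopropoxyphenyl)-2-(3,5-diisopropoxyphenyl)propyl]sulfonyl}-1-phenyl-1H-tetrazole
Conditions: (NH4)6Mo7O24·4H2O (15 mol %), 30% aq H2O2, EtOH, 0 °C to rt
Reagents that add atoms: hydrogen peroxide, OO
Why: Molybdate-catalysed sulfide-to-sulfone oxidation is selective for sulfur and should leave aryl ethers and the aryl bromide alone.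

Step 12
Reactants: 18 vanillin
Product: 19 4-isopropoxy-3-methoxybenzaldehyde
Conditions: 2-bromopropane, K2CO3, DMF, 60 °C
Reagents that add atoms: 2-bromopropane, CC(C)Br
Why: Williamson ether synthesis on the single phenol.

Step 13
Reactants: 17 5-{[(2S,3S)-3-(2-bromo-4,6-diisopropoxyphenyl)-3-(2,4-diisopropoxyphenyl)-2-(3,5-diisopropoxyphenyl)propyl]sulfonyl}-1-phenyl-1H-tetrazole; 19 4-isopropoxy-3-methoxybenzaldehyde
Product: 21 1-bromo-2-[(1S,2S,3E)-1-(2,4-diisopropoxyphenyl)-2-(3,5-diisopropoxyphenyl)-4-(4-isopropoxy-3-methoxyphenyl)but-3-en-1-yl]-3,5-diisopropoxybenzene, via potassiated sulfone 20 (not isolated)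
Conditions: KHMDS, DME, −65 °C; then 19, −65 °C to rt; aq NH4Cl
Reagents that add atoms: none
Why: Julia–Kocienski olefination (carbanion addition to the electron-rich aryl aldehyde, Smiles transfer of the tetrazole, elimination) should give the E-styrene, and with the carbanion on C1 the benzylic C2–H is never α to a carbonyl group.

Step 14
Reactants: 21 1-bromo-2-[(1S,2S,3E)-1-(2,4-diisopropoxyphenyl)-2-(3,5-diisopropoxyphenyl)-4-(4-isopropoxy-3-methoxyphenyl)but-3-en-1-yl]-3,5-diisopropoxybenzene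
Product: 22 (1E,2S,3S)-3-(2,4-diisopropoxyphenyl)-2-(3,5-diisopropoxyphenyl)-4,6-diisopropoxy-1-(4-isopropoxy-3-methoxybenzylidene)-2,3-dihydro-1H-indene
Conditions: Pd2(dba)3 (5 mol %), P(t-Bu)3·HBF4 (12 mol %), Cy2NMe (2 equiv), 1,4-dioxane, 70 °C, Ar
Reagents that add atoms: none
Why: Monoligated Pd(0) inserts into the hindered C7a–Br bond, the alkene binds, and syn-carbopalladation joins C7a to C1 with palladium on the exocyclic benzylic carbon; rotation about C1–C(exo) then brings H-1, the only β-hydrogen, syn to palladium and its loss gives the alkene. This is an intramolecular Mizoroki–Heck reaction of an aryl bromide with a 1,2-disubstituted alkene, an established entry to alkylidene-indanes. The single ring closes in the 5-exo-trig mode, favoured over 6-endo by tether length and by the normal styrene regiochemistry (aryl to the β-carbon, palladium benzylic). No stereocentre is created: the syn/syn sequence is stereospecific and turns the E-styrene into the alkene with the guaiacyl ring cis to C2 and trans to C7a (E), while C2 and C3 are spectators. The step needs insertion to beat C–H palladation of the neighbouring 2,4-diisopropoxyphenyl ring and must not allow hydridopalladium re-addition; the nearby alkene, the carboxylate-free medium, the moderate temperature and fast HBr removal by Cy2NMe should secure this.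

Step 15
Reactants: 22 (1E,2S,3S)-3-(2,4-diisopropoxyphenyl)-2-(3,5-diisopropoxyphenyl)-4,6-diisopropoxy-1-(4-isopropoxy-3-methoxybenzylidene)-2,3-dihydro-1H-indene
Product: 23 (1E,2S,3S)-3-(2,4-dihydroxyphenyl)-2-(3,5-dihydroxyphenyl)-1-(4-hydroxy-3-methoxybenzylidene)-2,3-dihydro-1H-indene-4,6-diol (CNP0122890.1)
Conditions: BCl3 (1 M in CH2Cl2, 3 equiv per ether), CH2Cl2, −78 to 0 °C; cold water
Reagents that add atoms: none
Why: Lewis-acid ether cleavage, in which BCl3 removes secondary alkyl groups from aryl ethers by SN1-like loss as 2-chloropropane much faster than it attacks a methyl ether, so the guaiacyl OMe should stay and the low temperature should keep the benzylidene from being protonated.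

Compound list
1 | 5-bromoresorcinol | Oc1cc(O)cc(Br)c1 | starting material
2 | 1-bromo-3,5-diisopropoxybenzene | CC(C)Oc1cc(Br)cc(OC(C)C)c1 | intermediate
3 | 1-bromo-2-iodo-3,5-diisopropoxybenzene | CC(C)Oc1cc(Br)c(I)c(OC(C)C)c1 | intermediate
4 | 2,4-dihydroxybenzaldehyde | O=Cc1ccc(O)cc1O | starting material
5 | 2-hydroxy-4-isopropoxybenzaldehyde | CC(C)Oc1ccc(C=O)c(O)c1 | intermediate
6 | (2-bromo-4,6-diisopropoxyphenyl)magnesium chloride | CC(C)Oc1cc(Br)c([Mg]Cl)c(OC(C)C)c1 | intermediate
7 | chloromagnesium 2-formyl-5-isopropoxyphenoxide | CC(C)Oc1ccc(C=O)c(O[Mg]Cl)c1 | intermediate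
8 | (±)-2-[(2-bromo-4,6-diisopropoxyphenyl)(hydroxy)methyl]-5-isopropoxyphenol | CC(C)Oc1ccc(C(O)c2c(Br)cc(OC(C)C)cc2OC(C)C)c(O)c1 | intermediate
9 | 3,5-dihydroxyphenylacetic acid | O=C(O)Cc1cc(O)cc(O)c1 | starting material
10 | isopropyl (3,5-diisopropoxyphenyl)acetate | CC(C)OC(=O)Cc1cc(OC(C)C)cc(OC(C)C)c1 | intermediate
11 | (3,5-diisopropoxyphenyl)acetaldehyde | O=CCc1cc(OC(C)C)cc(OC(C)C)c1 | intermediate
12 | (6E)-6-[(2-bromo-4,6-diisopropoxyphenyl)methylidene]-3-isopropoxycyclohexa-2,4-dien-1-one | O=C1C=C(OC(C)C)C=C/C1=C\c1c(Br)cc(OC(C)C)cc1OC(C)C | intermediate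
13 | (3S,4S)-4-(2-bromo-4,6-diisopropoxyphenyl)-3-(3,5-diisopropoxyphenyl)-7-isopropoxychroman-2-ol, 3,4-cis, both anomers | OC1Oc2cc(OC(C)C)ccc2[C@@H](c2c(Br)cc(OC(C)C)cc2OC(C)C)[C@H]1c1cc(OC(C)C)cc(OC(C)C)c1 | intermediate
14 | (2S,3S)-3-(2-bromo-4,6-diisopropoxyphenyl)-2-(3,5-diisopropoxyphenyl)-3-(2-hydroxy-4-isopropoxyphenyl)propan-1-ol | OC[C@H](c1cc(OC(C)C)cc(OC(C)C)c1)[C@@H](c1ccc(OC(C)C)cc1O)c1c(Br)cc(OC(C)C)cc1OC(C)C | intermediate
15 | (2S,3S)-3-(2-bromo-4,6-diisopropoxyphenyl)-3-(2,4-diisopropoxyphenyl)-2-(3,5-diisopropoxyphenyl)propan-1-ol | OC[C@H](c1cc(OC(C)C)cc(OC(C)C)c1)[C@@H](c1ccc(OC(C)C)cc1OC(C)C)c1c(Br)cc(OC(C)C)cc1OC(C)C | intermediate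
16 | (2S,3S)-triarylpropyl 1-phenyl-1H-tetrazol-5-yl sulfide (sulfur on C1) | c1ccccc1-n1nnnc1SC[C@H](c1cc(OC(C)C)cc(OC(C)C)c1)[C@@H](c1ccc(OC(C)C)cc1OC(C)C)c1c(Br)cc(OC(C)C)cc1OC(C)C | intermediate
17 | (2S,3S)-triarylpropyl 1-phenyl-1H-tetrazol-5-yl sulfone | O=S(=O)(C[C@H](c1cc(OC(C)C)cc(OC(C)C)c1)[C@@H](c1ccc(OC(C)C)cc1OC(C)C)c1c(Br)cc(OC(C)C)cc1OC(C)C)c1nnnn1-c1ccccc1 | intermediate
18 | vanillin | COc1cc(C=O)ccc1O | starting material
19 | 4-isopropoxy-3-methoxybenzaldehyde | COc1cc(C=O)ccc1OC(C)C | intermediate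
20 | potassium salt of the C1 carbanion of sulfone 17 | [K+].O=S(=O)([CH-][C@H](c1cc(OC(C)C)cc(OC(C)C)c1)[C@@H](c1ccc(OC(C)C)cc1OC(C)C)c1c(Br)cc(OC(C)C)cc1OC(C)C)c1nnnn1-c1ccccc1 | intermediate
21 | acyclic (S,S)-aryl bromide with E-styrene (Heck precursor) | COc1cc(/C=C/[C@H](c2cc(OC(C)C)cc(OC(C)C)c2)[C@@H](c2ccc(OC(C)C)cc2OC(C)C)c2c(Br)cc(OC(C)C)cc2OC(C)C)ccc1OC(C)C | intermediate
22 | (1E,2S,3S)-benzylidene-indane, hepta-O-isopropyl ether of the target | COc1cc(/C=C2/c3cc(OC(C)C)cc(OC(C)C)c3[C@H](c3ccc(OC(C)C)cc3OC(C)C)[C@H]2c2cc(OC(C)C)cc(OC(C)C)c2)ccc1OC(C)C | intermediate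
23 | (1E,2S,3S)-3-(2,4-dihydroxyphenyl)-2-(3,5-dihydroxyphenyl)-1-(4-hydroxy-3-methoxybenzylidene)-2,3-dihydro-1H-indene-4,6-diol | COc1cc(/C=C2/c3cc(O)cc(O)c3[C@H](c3ccc(O)cc3O)[C@H]2c2cc(O)cc(O)c2)ccc1O | target

Total step count: 15
Longest linear sequence: 11 (steps 1, 2, 4, 7, 8, 9, 10, 11, 13, 14, 15)

Steps most likely to fail

1. Step 14.
- What may go wrong: oxidative addition or insertion may be sluggish at the crowded ring-A carbon. Hydridopalladium re-addition may walk the double bond into the ring and erase C2. The neighbouring aryl ring may be palladated at C–H.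
- Fallback (sets out from 15 and 19, returns at 22): the C7a–C1 bond is made by a Parham cyclisation.
- Alcohol 15 is oxidised (TPAP cat., NMO·H2O, MeCN) to the (2S,3S)-triarylpropanoic acid F1.
- n-BuLi (2.2 equiv, THF, −100 to −78 °C) deprotonates the acid and exchanges bromine for lithium. Closure onto the carboxylate gives the trans-2,3-diarylindan-1-one F2. Any epimerisation at C2 runs towards the wanted trans isomer.
- Aldehyde 19 is reduced (NaBH4) to the benzyl alcohol F3, converted with SOCl2 into the benzyl chloride F4, and then with Mg into the benzyl Grignard reagent F5.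
- F5 adds to F2 (CeCl3, THF, −78 °C) to give the tertiary indanol F6.
- Mild acid-catalysed dehydration (cat. TsOH, CH2Cl2, rt) leads to 22.

2. Step 7.
- What may go wrong: attack on the methide carbon next to the twisted, di-ortho-substituted ring A may be slow. This could bring poor facial or cis/trans selectivity, self-condensation of the aldehyde, or Friedel–Crafts capture of the quinone methide by the electron-rich rings.
- Fallback (sets out from 8 and 10, returns at 14): Lewis-base catalysis under basic conditions replaces Brønsted-acid catalysis.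
- Ester 10 is saponified (LiOH, THF–H2O) to the arylacetic acid F7.
- Benzhydrol 8 is converted with p-toluenesulfinic acid into the bench-stable benzhydryl sulfone F8, from which base releases 12.
- F7 is activated (t-BuCOCl, i-Pr2NEt, CH2Cl2) as the mixed pivalic anhydride F9.
- The appropriate enantiomer of the isothiourea HyperBTM (10 mol %) mediates the known cis-selective Michael addition–lactonisation of F9 with 12. This gives the cis-dihydrocoumarin F10.
- LiBH4 (THF, 0 °C) opens F10 to diol 14.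

3. Step 15.
- What may go wrong: the electron-rich benzylidene may be protonated during the sevenfold dealkylation, followed by cationic ring closure or double-bond shift. Cleavage at the hindered ortho ethers may be incomplete. The methyl ether may be lost on warming.
- Fallback (sets out from 17 and 18, returns at 23): the acidic dealkylation is moved to a stage without an alkene, and the end-game becomes fluoride-based.
- Sulfone 17 is treated with BCl3 (CH2Cl2, −78 °C to rt) to give the hexaphenol sulfone F11.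
- Silylation (TBSCl, imidazole, DMF) gives the hexa-TBS sulfone F12.
- Vanillin 18 is silylated to O-TBS-vanillin F13.
- Julia–Kocienski olefination of F12 with F13 (KHMDS, DME) gives the hepta-TBS aryl bromide F14.
- The Heck conditions of step 14 give the hepta-TBS benzylidene-indane F15.
- Et3N·3HF (THF, 0 °C) releases 23.

Further compounds
F1 | step 14 | (2S,3S)-3-(2-bromo-4,6-diisopropoxyphenyl)-3-(2,4-diisopropoxyphenyl)-2-(3,5-diisopropoxyphenyl)propanoic acid | OC(=O)[C@H](c1cc(OC(C)C)cc(OC(C)C)c1)[C@@H](c1ccc(OC(C)C)cc1OC(C)C)c1c(Br)cc(OC(C)C)cc1OC(C)C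
F2 | step 14 | (2S,3S)-3-(2,4-diisopropoxyphenyl)-2-(3,5-diisopropoxyphenyl)-4,6-diisopropoxyindan-1-one (trans) | O=C1c2cc(OC(C)C)cc(OC(C)C)c2[C@H](c2ccc(OC(C)C)cc2OC(C)C)[C@H]1c1cc(OC(C)C)cc(OC(C)C)c1
F3 | step 14 | (4-isopropoxy-3-methoxyphenyl)methanol | COc1cc(CO)ccc1OC(C)C
F4 | step 14 | 4-(chloromethyl)-1-isopropoxy-2-methoxybenzene | COc1cc(CCl)ccc1OC(C)C
F5 | step 14 | (4-isopropoxy-3-methoxybenzyl)magnesium chloride | COc1cc(C[Mg]Cl)ccc1OC(C)C
F6 | step 14 | (2S,3S)-1-(4-isopropoxy-3-methoxybenzyl)-3-(2,4-diisopropoxyphenyl)-2-(3,5-diisopropoxyphenyl)-4,6-diisopropoxyindan-1-ol (C1 not defined) | COc1cc(CC2(O)c3cc(OC(C)C)cc(OC(C)C)c3[C@H](c3ccc(OC(C)C)cc3OC(C)C)[C@H]2c2cc(OC(C)C)cc(OC(C)C)c2)ccc1OC(C)C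
F7 | step 7 | (3,5-diisopropoxyphenyl)acetic acid | O=C(O)Cc1cc(OC(C)C)cc(OC(C)C)c1
F8 | step 7 | (±)-2-[(2-bromo-4,6-diisopropoxyphenyl)(4-methylphenylsulfonyl)methyl]-5-isopropoxyphenol | Cc1ccc(cc1)S(=O)(=O)C(c1ccc(OC(C)C)cc1O)c1c(Br)cc(OC(C)C)cc1OC(C)C
F9 | step 7 | (3,5-diisopropoxyphenyl)acetic pivalic anhydride | CC(C)(C)C(=O)OC(=O)Cc1cc(OC(C)C)cc(OC(C)C)c1
F10 | step 7 | (3S,4S)-4-(2-bromo-4,6-diisopropoxyphenyl)-3-(3,5-diisopropoxyphenyl)-7-isopropoxychroman-2-one (cis) | O=C1Oc2cc(OC(C)C)ccc2[C@@H](c2c(Br)cc(OC(C)C)cc2OC(C)C)[C@H]1c1cc(OC(C)C)cc(OC(C)C)c1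
F11 | step 15 | hexaphenol of sulfone 17 | O=S(=O)(C[C@H](c1cc(O)cc(O)c1)[C@@H](c1ccc(O)cc1O)c1c(Br)cc(O)cc1O)c1nnnn1-c1ccccc1
F12 | step 15 | hexa-O-TBS analogue of sulfone 17 | O=S(=O)(C[C@H](c1cc(O[Si](C)(C)C(C)(C)C)cc(O[Si](C)(C)C(C)(C)C)c1)[C@@H](c1ccc(O[Si](C)(C)C(C)(C)C)cc1O[Si](C)(C)C(C)(C)C)c1c(Br)cc(O[Si](C)(C)C(C)(C)C)cc1O[Si](C)(C)C(C)(C)C)c1nnnn1-c1ccccc1
F13 | step 15 | 4-(tert-butyldimethylsilyloxy)-3-methoxybenzaldehyde | COc1cc(C=O)ccc1O[Si](C)(C)C(C)(C)C
F14 | step 15 | hepta-O-TBS analogue of aryl bromide 21 | COc1cc(/C=C/[C@H](c2cc(O[Si](C)(C)C(C)(C)C)cc(O[Si](C)(C)C(C)(C)C)c2)[C@@H](c2ccc(O[Si](C)(C)C(C)(C)C)cc2O[Si](C)(C)C(C)(C)C)c2c(Br)cc(O[Si](C)(C)C(C)(C)C)cc2O[Si](C)(C)C(C)(C)C)ccc1O[Si](C)(C)C(C)(C)C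
F15 | step 15 | hepta-O-TBS analogue of benzylidene-indane 22 | COc1cc(/C=C2/c3cc(O[Si](C)(C)C(C)(C)C)cc(O[Si](C)(C)C(C)(C)C)c3[C@H](c3ccc(O[Si](C)(C)C(C)(C)C)cc3O[Si](C)(C)C(C)(C)C)[C@H]2c2cc(O[Si](C)(C)C(C)(C)C)cc(O[Si](C)(C)C(C)(C)C)c2)ccc1O[Si](C)(C)C(C)(C)C
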